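**Retrosynthetic overview**

1. Ring A is made last. Its acetoxy-bearing quaternary carbon is separated from the five hydrindane stereocentres by the exocyclic CH2 and lies 1,4 to the CHBr carbon. It is taken as the alpha-carbon of aldehyde 21: Michael addition to methyl vinyl ketone forms its bond to the ring CH2, and aldol condensation forms the enone C=C (catalyst-controlled Robinson annulation).
2. On enone 25 the saturated alpha-carbon is gem-dimethylated, and the ketone carbon becomes CHBr (conjugate reduction/enol triflate, triflate-to-bromide exchange, hydrogen-atom-transfer hydrogenation). Desilylation follows.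
3. Ring B comes from 4,4-dimethoxycyclohexa-2,5-dienone: asymmetric vinyl addition, then methylation and trans-selective bromoethylation at the future angular carbon.
4. Ring C is closed by 5-exo radical cyclisation onto an enoate. On ring B the ketone becomes the equatorial bromide and the masked ketone becomes the axial tertiary carbinol. The ester arm is extended to the alpha-acetoxy aldehyde.
5. Order of ring formation: B (from dienone 1), C (step 5), A (step 15).

Key step: step 15

Assumption: 2-bromoethyl trifluoromethanesulfonate (5) is treated as a purchasable reagent (otherwise one operation from 2-bromoethanol and Tf2O).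

Hydrindane locants used in all names: C1 carries the side chain, C3a the angular methyl, C4 the bromine, C7 the carbinol carbon, C7a the ring-fusion hydrogen. Ring B is the six-membered ring, ring C the five-membered ring, ring A the acetoxycyclohexane.

**Route**

Step 1
Reactants: 1 4,4-dimethoxycyclohexa-2,5-dien-1-one; 2 potassium vinyltrifluoroborate
Product: 3 (R)-4,4-dimethoxy-5-vinylcyclohex-2-en-1-one
Conditions: [Rh(cod)2]BF4 (3 mol %), (R)-BINAP (3.3 mol %), Et3N, toluene/H2O, 30 °C
Reagents that add atoms: none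
Why: Rhodium-catalysed asymmetric 1,4-addition of an alkenyltrifluoroborate (Hayashi–Miyaura reaction) to one of the two homotopic enone arms sets C5; (R)-BINAP is expected to give the R adduct by analogy with cyclohex-2-enone, and the mono-adduct is too hindered next to the ketal to add a second vinyl group.

Step 2
Reactants: 3 (R)-4,4-dimethoxy-5-vinylcyclohex-2-en-1-one
Product: 4 (5S,6RS)-4,4-dimethoxy-6-methyl-5-vinylcyclohex-2-en-1-one
Conditions: LiN(i-Pr)2, MeI, THF, −78 → −40 °C
Reagents that add atoms: iodomethane, CI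
Why: Kinetic alpha'-enolate methylation; the ketone can enolise only toward C6 (the other side is vinylic and C4 is quaternary), and the C6 configuration is irrelevant because step 3 flattens it again.

Step 3
Reactants: 4 (5S,6RS)-4,4-dimethoxy-6-methyl-5-vinylcyclohex-2-en-1-one; 5 2-bromoethyl trifluoromethanesulfonate
Product: 6 (5S,6S)-6-(2-bromoethyl)-4,4-dimethoxy-6-methyl-5-vinylcyclohex-2-en-1-one
Conditions: LiN(i-Pr)2, THF, −78 → 0 °C; then 5, −78 → −20 °C
Reagents that add atoms: none
Why: Enolate C-alkylation with a primary alkyl triflate (lithium counter-ion, no polar additive, to favour C over O) builds the quaternary carbon; allylic 1,2-strain with the C6 methyl holds the C5 vinyl group pseudoaxial, so the electrophile should enter anti to it and the bromoethyl arm end trans to vinyl (the later trans ring fusion).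

Step 4
Reactants: 6 (5S,6S)-6-(2-bromoethyl)-4,4-dimethoxy-6-methyl-5-vinylcyclohex-2-en-1-one; 7 methyl acrylate
Product: 8 methyl (E)-3-[(1S,2S)-2-(2-bromoethyl)-6,6-dimethoxy-2-methyl-3-oxocyclohex-4-en-1-yl]acrylate
Conditions: 7 (10 equiv), second-generation Hoveyda–Grubbs catalyst (10 mol %), toluene, 80 °C
Reagents that add atoms: none
Why: Olefin cross-metathesis of the terminal vinyl group with excess acrylate should give the E-enoate; the ring enone, the ketal and the primary bromide are inert to the ruthenium carbene.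

Step 5
Reactants: 8 methyl (E)-3-[(1S,2S)-2-(2-bromoethyl)-6,6-dimethoxy-2-methyl-3-oxocyclohex-4-en-1-yl]acrylate
Product: 9 methyl 2-[(1S,3aS,7aS)-7,7-dimethoxy-3a-methyl-4-oxo-2,3,3a,4,7,7a-hexahydro-1H-inden-1-yl]acetate
Conditions: Bu3SnH (slow addition), AIBN (cat.), benzene, 80 °C, high dilution
Reagents that add atoms: none
Why: Tin-hydride chain 5-exo-trig radical cyclisation of the primary alkyl radical onto the enoate closes ring C; the two arms are fixed trans on ring B so only the trans-hydrindane can form, and the chair-like transition state with the enoate terminus pseudoequatorial should place CH2CO2Me at C1 cis to 7a-H and anti to the angular methyl.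

Step 6
Reactants: 9 methyl 2-[(1S,3aS,7aS)-7,7-dimethoxy-3a-methyl-4-oxo-2,3,3a,4,7,7a-hexahydro-1H-inden-1-yl]acetate
Product: 11 methyl 2-[(1S,3aS,7aS)-7,7-dimethoxy-3a-methyl-4-(trifluoromethylsulfonyloxy)-2,3,3a,6,7,7a-hexahydro-1H-inden-1-yl]acetate, via lithium enolate 10 (not isolated)
Conditions: LiBH(s-Bu)3, THF, −78 °C; then PhNTf2, −78 → 0 °C
Reagents that add atoms: N-phenylbis(trifluoromethanesulfonimide), O=S(=O)(N(c1ccccc1)S(=O)(=O)C(F)(F)F)C(F)(F)F
Why: Conjugate reduction of the beta-unsubstituted enone by the bulky borohydride (1,2-attack is blocked by the neighbouring quaternary carbon) gives one regiodefined enolate, which PhNTf2 traps on oxygen; the methyl ester is untouched at −78 °C.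

Step 7
Reactants: 11 methyl 2-[(1S,3aS,7aS)-7,7-dimethoxy-3a-methyl-4-(trifluoromethylsulfonyloxy)-2,3,3a,6,7,7a-hexahydro-1H-inden-1-yl]acetate
Product: 12 methyl 2-[(1S,3aS,7aS)-4-bromo-7,7-dimethoxy-3a-methyl-2,3,3a,6,7,7a-hexahydro-1H-inden-1-yl]acetate
Conditions: Ni(OAc)2·4H2O (10 mol %), 1,5-cyclooctadiene, Zn (20 mol %), LiBr, DMA/THF, rt
Reagents that add atoms: lithium bromide, [Li+].[Br-]
Why: Nickel-catalysed triflate-to-bromide exchange of an enol triflate (oxidative addition to zerovalent nickel, anion exchange, C–Br reductive elimination) under neutral conditions that spare ketal and ester.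

Step 8
Reactants: 12 methyl 2-[(1S,3aS,7aS)-4-bromo-7,7-dimethoxy-3a-methyl-2,3,3a,6,7,7a-hexahydro-1H-inden-1-yl]acetate
Product: 13 methyl 2-[(1S,3aS,4S,7aS)-4-bromo-7,7-dimethoxy-3a-methyloctahydro-1H-inden-1-yl]acetate
Conditions: Mn(dpm)3 (10 mol %), PhSiH3, t-BuOOH, i-PrOH, rt
Reagents that add atoms: none
Why: Manganese-hydride hydrogen-atom-transfer hydrogenation keeps the C–Br bond: H adds to C5 and the alpha-bromo radical at C4 should take its hydrogen axially on the face anti to the axial angular methyl, so bromine ends equatorial and cis to the 3a-methyl (4S).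

Step 9
Reactants: 13 methyl 2-[(1S,3aS,4S,7aS)-4-bromo-7,7-dimethoxy-3a-methyloctahydro-1H-inden-1-yl]acetate
Product: 14 methyl 2-[(1S,3aS,4S,7aS)-4-bromo-3a-methyl-7-oxooctahydro-1H-inden-1-yl]acetate
Conditions: PPTS (cat.), acetone/H2O, rt → 40 °C
Reagents that add atoms: water, O
Why: Acid-catalysed hydrolysis of the dimethyl ketal under mild, weakly acidic conditions, chosen because the ring-fusion hydrogen next to the new ketone is epimerisable toward the cis-hydrindanone.

Step 10
Reactants: 14 methyl 2-[(1S,3aS,4S,7aS)-4-bromo-3a-methyl-7-oxooctahydro-1H-inden-1-yl]acetate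
Product: 15 methyl 2-[(1S,3aS,4S,7R,7aS)-4-bromo-7-hydroxy-3a,7-dimethyloctahydro-1H-inden-1-yl]acetate
Conditions: MeMgBr, CeCl3, THF, −78 °C
Reagents that add atoms: methylmagnesium bromide, C[Mg]Br
Why: Organocerium 1,2-addition (non-basic, so neither enolisation at C7a nor attack on the ester should compete); the axial trajectory is blocked by the 1,3-diaxial angular methyl, so methyl is delivered equatorially and the tertiary hydroxyl ends axial, cis to the 3a-methyl (7R).

Step 11
Reactants: 15 methyl 2-[(1S,3aS,4S,7R,7aS)-4-bromo-7-hydroxy-3a,7-dimethyloctahydro-1H-inden-1-yl]acetate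
Product: 16 methyl 2-[(1S,3aS,4S,7R,7aS)-4-bromo-3a,7-dimethyl-7-(trimethylsilyloxy)octahydro-1H-inden-1-yl]acetate
Conditions: Me3SiOTf, 2,6-lutidine, CH2Cl2, −78 → 0 °C
Reagents that add atoms: trimethylsilyl trifluoromethanesulfonate, C[Si](C)(C)OS(=O)(=O)C(F)(F)F
Why: Silylation of the hindered axial tertiary alcohol with a silyl triflate and a hindered pyridine base; the tertiary trimethylsilyl ether is shielded enough to be carried to step 20.

Step 12
Reactants: 16 methyl 2-[(1S,3aS,4S,7R,7aS)-4-bromo-3a,7-dimethyl-7-(trimethylsilyloxy)octahydro-1H-inden-1-yl]acetate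
Product: 17 2-[(1S,3aS,4S,7R,7aS)-4-bromo-3a,7-dimethyl-7-(trimethylsilyloxy)octahydro-1H-inden-1-yl]acetaldehyde
Conditions: i-Bu2AlH (1.1 equiv), CH2Cl2, −78 °C; aq. potassium sodium tartrate
Reagents that add atoms: none
Why: Partial hydride reduction of the methyl ester at −78 °C stops at the aluminium hemiacetal, which gives the aldehyde on work-up; the secondary bromide and the silyl ether are inert.

Step 13
Reactants: 17 2-[(1S,3aS,4S,7R,7aS)-4-bromo-3a,7-dimethyl-7-(trimethylsilyloxy)octahydro-1H-inden-1-yl]acetaldehyde; 18 vinylmagnesium bromide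
Product: 20 1-[(1S,3aS,4S,7R,7aS)-4-bromo-3a,7-dimethyl-7-(trimethylsilyloxy)octahydro-1H-inden-1-yl]but-3-en-2-yl acetate (both C2 epimers), via bromomagnesium alkoxide 19 (not isolated)
Conditions: CH2=CHMgBr, THF, −78 °C; then Ac2O, DMAP (cat.), −78 °C → rt
Reagents that add atoms: acetic anhydride, CC(=O)OC(C)=O
Why: Grignard 1,2-addition to the aldehyde followed by O-acylation of the magnesium alkoxide in the same flask; the new carbinol carbon forms as both epimers, which is harmless because it is flattened to an enamine in step 15.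

Step 14
Reactants: 20 1-[(1S,3aS,4S,7R,7aS)-4-bromo-3a,7-dimethyl-7-(trimethylsilyloxy)octahydro-1H-inden-1-yl]but-3-en-2-yl acetate
Product: 21 1-[(1S,3aS,4S,7R,7aS)-4-bromo-3a,7-dimethyl-7-(trimethylsilyloxy)octahydro-1H-inden-1-yl]-3-oxopropan-2-yl acetate (alpha-acetoxy aldehyde, both epimers at the acetoxy carbon)
Conditions: O3, CH2Cl2, −78 °C; then PPh3, −78 °C → rt; used crude
Reagents that add atoms: ozone, [O-][O+]=O
Why: Ozonolysis of the terminal alkene with reductive work-up gives the alpha-acetoxy aldehyde; it is used without chromatography to avoid hydrate formation and acetyl migration.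

Step 15
Reactants: 21 alpha-acetoxy aldehyde (both epimers); 22 methyl vinyl ketone
Product: 25 (1R)-1-{[(1S,3aS,4S,7R,7aS)-4-bromo-3a,7-dimethyl-7-(trimethylsilyloxy)octahydro-1H-inden-1-yl]methyl}-4-oxocyclohex-2-en-1-yl acetate, via Michael adduct 23 (not isolated), via aldol 24 (not isolated)
Conditions: 1-[(1R,2R)-2-aminocyclohexyl]-3-[3,5-bis(trifluoromethyl)phenyl]thiourea (20 mol %), PhCO2H (20 mol %), 22 (3 equiv), toluene, 0 °C → rt; then 45 °C
Reagents that add atoms: none
Why: Proposed new method: condensation of the primary amine with 21 erases the acetoxy-bearing stereocentre as a trisubstituted N–H enamine, which adds through that carbon to thiourea-bound 22 to give keto aldehyde 23; the methyl ketone of 23 then attacks the now non-enolisable aldehyde through its own enamine (6-enolendo-exo-trig aldol, closing ring A) and aldol 24 loses water to the enone. The closest known reaction is the primary-amine-catalysed enantioselective Robinson annulation of alpha-alkyl and alpha-aryl branched aldehydes with methyl vinyl ketone to 4,4-disubstituted cyclohexenones; an alpha-acyloxy aldehyde as the donor is the untested element. The new quaternary centre (R in 25) should be set by the catalyst alone, because the hydrindane stereocentres lie beyond the CH2 linker, so both epimers of 21 converge; the (1S,2S) catalyst is used instead if a pilot run shows the opposite sense. The step needs one enamine geometry and one open face: an N–H···O=C hydrogen bond to the acetate carbonyl should hold the Z-enamine, and the thiourea should deliver the enone to the face away from the cyclohexane backbone. The acid co-catalyst keeps the free amine concentration low so that O-to-N acetyl transfer stays slow, and dehydration under the same weakly acidic amine-salt conditions (no base) should limit acetyl migration in 24.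

Step 16
Reactants: 25 (1R)-1-{[hydrindanyl]methyl}-4-oxocyclohex-2-en-1-yl acetate
Product: 27 1-{[(1S,3aS,4S,7R,7aS)-4-bromo-3a,7-dimethyl-7-(trimethylsilyloxy)octahydro-1H-inden-1-yl]methyl}-5,5-dimethyl-4-oxocyclohex-2-en-1-yl acetate (C1 as in 25), via monomethyl enone 26 (not isolated)
Conditions: LiN(SiMe3)2 (1.1 equiv), THF/DMPU, −78 °C, MeI; then LiN(SiMe3)2 (1.2 equiv), MeI, −78 → −20 °C, same flask
Reagents that add atoms: iodomethane, CI
Why: Two successive kinetic alpha'-enolate methylations at C5, the only enolisable position of the ketone; the silazide base is weak enough to leave the acetate methyl largely untouched while it fully deprotonates the ketone.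

Step 17
Reactants: 27 5,5-dimethyl-4-oxocyclohex-2-en-1-yl acetate derivative
Product: 29 1-{[(1S,3aS,4S,7R,7aS)-4-bromo-3a,7-dimethyl-7-(trimethylsilyloxy)octahydro-1H-inden-1-yl]methyl}-5,5-dimethyl-4-(trifluoromethylsulfonyloxy)cyclohex-3-en-1-yl acetate (C1 as in 25), via lithium enolate 28 (not isolated)
Conditions: LiBH(s-Bu)3, THF, −78 °C; then PhNTf2, −78 → 0 °C
Reagents that add atoms: N-phenylbis(trifluoromethanesulfonimide), O=S(=O)(N(c1ccccc1)S(=O)(=O)C(F)(F)F)C(F)(F)F
Why: Conjugate hydride reduction of the enone (the gem-dimethyl group blocks 1,2-attack) gives the enolate on the former alkene side only, which PhNTf2 traps as the enol triflate.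

Step 18
Reactants: 29 enol triflate
Product: 30 4-bromo-1-{[(1S,3aS,4S,7R,7aS)-4-bromo-3a,7-dimethyl-7-(trimethylsilyloxy)octahydro-1H-inden-1-yl]methyl}-5,5-dimethylcyclohex-3-en-1-yl acetate (C1 as in 25)
Conditions: Ni(OAc)2·4H2O (10 mol %), 1,5-cyclooctadiene, Zn (20 mol %), LiBr, DMA/THF, rt
Reagents that add atoms: lithium bromide, [Li+].[Br-]
Why: Nickel-catalysed triflate-to-bromide exchange as in step 7; the hindered secondary alkyl bromide on ring B should not be activated by ligand-free zerovalent nickel at room temperature.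

Step 19
Reactants: 30 alkenyl bromide
Product: 31 (1S,4S)-4-bromo-1-{[(1S,3aS,4S,7R,7aS)-4-bromo-3a,7-dimethyl-7-(trimethylsilyloxy)octahydro-1H-inden-1-yl]methyl}-3,3-dimethylcyclohexyl acetate
Conditions: Mn(dpm)3 (10 mol %), PhSiH3, t-BuOOH, i-PrOH, rt
Reagents that add atoms: none
Why: Hydrogen-atom-transfer hydrogenation as in step 8: with the CH2-hydrindanyl arm equatorial and the acetoxy group axial, the alpha-bromo radical should be reduced axially, anti to the adjacent axial methyl, so bromine ends equatorial and cis to the acetoxy group.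

Step 20
Reactants: 31 silyl ether
Product: 32 target CNP0221847.1
Conditions: HF·pyridine, pyridine, THF, 0 °C → rt
Reagents that add atoms: none
Why: Fluoride cleavage of the tertiary trimethylsilyl ether under buffered, non-basic conditions that leave the tertiary acetate and both secondary bromides untouched.

**Compound list**

1 | 4,4-dimethoxycyclohexa-2,5-dien-1-one | COC1(OC)C=CC(=O)C=C1 | starting material
2 | potassium vinyltrifluoroborate | [K+].C=C[B-](F)(F)F | starting material
3 | (R)-4,4-dimethoxy-5-vinylcyclohex-2-en-1-one | COC1(OC)C=CC(=O)C[C@@H]1C=C | intermediate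
4 | (5S,6RS)-4,4-dimethoxy-6-methyl-5-vinylcyclohex-2-en-1-one (C5 as in 3, both C6 epimers) | COC1(OC)C=CC(=O)C(C)[C@@H]1C=C | intermediate
5 | 2-bromoethyl trifluoromethanesulfonate | BrCCOS(=O)(=O)C(F)(F)F | starting material
6 | (5S,6S)-6-(2-bromoethyl)-4,4-dimethoxy-6-methyl-5-vinylcyclohex-2-en-1-one (bromoethyl trans to vinyl) | COC1(OC)C=CC(=O)[C@@](C)(CCBr)[C@@H]1C=C | intermediate
7 | methyl acrylate | C=CC(=O)OC | starting material
8 | methyl (E)-3-[(1S,2S)-2-(2-bromoethyl)-6,6-dimethoxy-2-methyl-3-oxocyclohex-4-en-1-yl]acrylate | COC1(OC)C=CC(=O)[C@@](C)(CCBr)[C@@H]1/C=C/C(=O)OC | intermediate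
9 | methyl 2-[(1S,3aS,7aS)-7,7-dimethoxy-3a-methyl-4-oxo-2,3,3a,4,7,7a-hexahydro-1H-inden-1-yl]acetate (trans-fused; side chain cis to 7a-H, anti to 3a-methyl) | COC(=O)C[C@@H]2CC[C@]3(C)C(=O)C=CC(OC)(OC)[C@@H]23 | intermediate
10 | lithium enolate of the C4 ketone of 9 after conjugate reduction (C4=C5 enolate) | COC(=O)C[C@@H]2CC[C@]3(C)C(O[Li])=CCC(OC)(OC)[C@@H]23 | intermediate
11 | methyl 2-[(1S,3aS,7aS)-7,7-dimethoxy-3a-methyl-4-(trifluoromethylsulfonyloxy)-2,3,3a,6,7,7a-hexahydro-1H-inden-1-yl]acetate | COC(=O)C[C@@H]2CC[C@]3(C)C(OS(=O)(=O)C(F)(F)F)=CCC(OC)(OC)[C@@H]23 | intermediate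
12 | methyl 2-[(1S,3aS,7aS)-4-bromo-7,7-dimethoxy-3a-methyl-2,3,3a,6,7,7a-hexahydro-1H-inden-1-yl]acetate | COC(=O)C[C@@H]2CC[C@]3(C)C(Br)=CCC(OC)(OC)[C@@H]23 | intermediate
13 | methyl 2-[(1S,3aS,4S,7aS)-4-bromo-7,7-dimethoxy-3a-methyloctahydro-1H-inden-1-yl]acetate (Br equatorial, cis to 3a-methyl) | COC(=O)C[C@@H]2CC[C@]3(C)[C@@H](Br)CCC(OC)(OC)[C@@H]23 | intermediate
14 | methyl 2-[(1S,3aS,4S,7aS)-4-bromo-3a-methyl-7-oxooctahydro-1H-inden-1-yl]acetate | COC(=O)C[C@@H]2CC[C@]3(C)[C@@H](Br)CCC(=O)[C@@H]23 | intermediate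
15 | methyl 2-[(1S,3aS,4S,7R,7aS)-4-bromo-7-hydroxy-3a,7-dimethyloctahydro-1H-inden-1-yl]acetate (7-OH axial, cis to 3a-methyl) | COC(=O)C[C@@H]2CC[C@]3(C)[C@@H](Br)CC[C@@](C)(O)[C@@H]23 | intermediate
16 | methyl 2-[(1S,3aS,4S,7R,7aS)-4-bromo-3a,7-dimethyl-7-(trimethylsilyloxy)octahydro-1H-inden-1-yl]acetate | COC(=O)C[C@@H]2CC[C@]3(C)[C@@H](Br)CC[C@@](C)(O[Si](C)(C)C)[C@@H]23 | intermediate
17 | 2-[(1S,3aS,4S,7R,7aS)-4-bromo-3a,7-dimethyl-7-(trimethylsilyloxy)octahydro-1H-inden-1-yl]acetaldehyde | O=CC[C@@H]2CC[C@]3(C)[C@@H](Br)CC[C@@](C)(O[Si](C)(C)C)[C@@H]23 | intermediate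
18 | vinylmagnesium bromide | C=C[Mg]Br | starting material
19 | bromomagnesium 1-[(1S,3aS,4S,7R,7aS)-4-bromo-3a,7-dimethyl-7-(trimethylsilyloxy)octahydro-1H-inden-1-yl]but-3-en-2-olate (both C2 epimers) | C=CC(O[Mg]Br)C[C@@H]2CC[C@]3(C)[C@@H](Br)CC[C@@](C)(O[Si](C)(C)C)[C@@H]23 | intermediate
20 | 1-[(1S,3aS,4S,7R,7aS)-4-bromo-3a,7-dimethyl-7-(trimethylsilyloxy)octahydro-1H-inden-1-yl]but-3-en-2-yl acetate (both C2 epimers) | CC(=O)OC(C=C)C[C@@H]2CC[C@]3(C)[C@@H](Br)CC[C@@](C)(O[Si](C)(C)C)[C@@H]23 | intermediate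
21 | 1-[(1S,3aS,4S,7R,7aS)-4-bromo-3a,7-dimethyl-7-(trimethylsilyloxy)octahydro-1H-inden-1-yl]-3-oxopropan-2-yl acetate (both epimers at the acetoxy carbon) | CC(=O)OC(C=O)C[C@@H]2CC[C@]3(C)[C@@H](Br)CC[C@@](C)(O[Si](C)(C)C)[C@@H]23 | intermediate
22 | methyl vinyl ketone (but-3-en-2-one) | CC(=O)C=C | starting material
23 | (2R)-2-{[(1S,3aS,4S,7R,7aS)-4-bromo-3a,7-dimethyl-7-(trimethylsilyloxy)octahydro-1H-inden-1-yl]methyl}-1,5-dioxohexan-2-yl acetate | CC(=O)O[C@](C=O)(CCC(C)=O)C[C@@H]2CC[C@]3(C)[C@@H](Br)CC[C@@](C)(O[Si](C)(C)C)[C@@H]23 | intermediate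
24 | (1R)-1-{[(1S,3aS,4S,7R,7aS)-4-bromo-3a,7-dimethyl-7-(trimethylsilyloxy)octahydro-1H-inden-1-yl]methyl}-2-hydroxy-4-oxocyclohexyl acetate (both carbinol epimers) | CC(=O)O[C@]1(C[C@@H]2CC[C@]3(C)[C@@H](Br)CC[C@@](C)(O[Si](C)(C)C)[C@@H]23)C(O)CC(=O)CC1 | intermediate
25 | (1R)-1-{[(1S,3aS,4S,7R,7aS)-4-bromo-3a,7-dimethyl-7-(trimethylsilyloxy)octahydro-1H-inden-1-yl]methyl}-4-oxocyclohex-2-en-1-yl acetate | CC(=O)O[C@]1(C[C@@H]2CC[C@]3(C)[C@@H](Br)CC[C@@](C)(O[Si](C)(C)C)[C@@H]23)C=CC(=O)CC1 | intermediate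
26 | 1-{[(1S,3aS,4S,7R,7aS)-4-bromo-3a,7-dimethyl-7-(trimethylsilyloxy)octahydro-1H-inden-1-yl]methyl}-5-methyl-4-oxocyclohex-2-en-1-yl acetate (C1 as in 25, both C5 epimers) | CC(=O)O[C@]1(C[C@@H]2CC[C@]3(C)[C@@H](Br)CC[C@@](C)(O[Si](C)(C)C)[C@@H]23)C=CC(=O)C(C)C1 | intermediate
27 | 1-{[(1S,3aS,4S,7R,7aS)-4-bromo-3a,7-dimethyl-7-(trimethylsilyloxy)octahydro-1H-inden-1-yl]methyl}-5,5-dimethyl-4-oxocyclohex-2-en-1-yl acetate (C1 as in 25) | CC(=O)O[C@]1(C[C@@H]2CC[C@]3(C)[C@@H](Br)CC[C@@](C)(O[Si](C)(C)C)[C@@H]23)C=CC(=O)C(C)(C)C1 | intermediate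
28 | lithium enolate of 27 after conjugate reduction (C3=C4 enolate of the cyclohexyl acetate) | CC(=O)O[C@]1(C[C@@H]2CC[C@]3(C)[C@@H](Br)CC[C@@](C)(O[Si](C)(C)C)[C@@H]23)CC=C(O[Li])C(C)(C)C1 | intermediate
29 | 1-{[(1S,3aS,4S,7R,7aS)-4-bromo-3a,7-dimethyl-7-(trimethylsilyloxy)octahydro-1H-inden-1-yl]methyl}-5,5-dimethyl-4-(trifluoromethylsulfonyloxy)cyclohex-3-en-1-yl acetate (C1 as in 25) | CC(=O)O[C@]1(C[C@@H]2CC[C@]3(C)[C@@H](Br)CC[C@@](C)(O[Si](C)(C)C)[C@@H]23)CC=C(OS(=O)(=O)C(F)(F)F)C(C)(C)C1 | intermediate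
30 | 4-bromo-1-{[(1S,3aS,4S,7R,7aS)-4-bromo-3a,7-dimethyl-7-(trimethylsilyloxy)octahydro-1H-inden-1-yl]methyl}-5,5-dimethylcyclohex-3-en-1-yl acetate (C1 as in 25) | CC(=O)O[C@]1(C[C@@H]2CC[C@]3(C)[C@@H](Br)CC[C@@](C)(O[Si](C)(C)C)[C@@H]23)CC=C(Br)C(C)(C)C1 | intermediate
31 | (1S,4S)-4-bromo-1-{[(1S,3aS,4S,7R,7aS)-4-bromo-3a,7-dimethyl-7-(trimethylsilyloxy)octahydro-1H-inden-1-yl]methyl}-3,3-dimethylcyclohexyl acetate (Br cis to OAc) | CC(=O)O[C@]1(C[C@@H]2CC[C@]3(C)[C@@H](Br)CC[C@@](C)(O[Si](C)(C)C)[C@@H]23)CC[C@H](Br)C(C)(C)C1 | intermediate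
32 | (1S,4S)-4-bromo-1-{[(1S,3aS,4S,7R,7aS)-4-bromo-7-hydroxy-3a,7-dimethyloctahydro-1H-inden-1-yl]methyl}-3,3-dimethylcyclohexyl acetate (CNP0221847.1) | CC(=O)O[C@]1(C[C@@H]2CC[C@]3(C)[C@@H](Br)CC[C@@](C)(O)[C@@H]23)CC[C@H](Br)C(C)(C)C1 | target

**Summary**

Total step count: 20. Longest linear sequence: 20 steps (1 to 32).

**Steps most likely to fail, with fallbacks**

Step 15 (Proposed new method). The enamine of the acetoxy aldehyde may form slowly or as a mixture of geometries, which would erode face selection. The acetyl group may also shift to the catalyst nitrogen, or migrate and be eliminated in aldol 24. The fallback uses known reactions, sets out from ester 16 and returns at enone 25. The bis-Grignard reagent from 2,2-bis(2-bromoethyl)-1,3-dioxolane and Mg adds twice to the ester carbon and closes a symmetric ring A, giving the spiro-ketal tertiary alcohol F1. Acetylation (Ac2O, DMAP, Et3N) gives the tertiary acetate F2. Transketalisation (I2 cat., acetone) gives the prochiral 4-acetoxy-4-alkylcyclohexanone F3. Enantiotopic-group-selective deprotonation with lithium bis[(S)-1-phenylethyl]amide in the presence of Me3SiCl at −100 °C gives the silyl enol ether F4; the antipodal amide is used if the other arm is enolised. Saegusa–Ito oxidation (Pd(OAc)2, MeCN) then gives 25. The acetoxy carbon is again set by a reagent and not by the remote hydrindane.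

Step 5. The primary radical may take hydrogen from the stannane before the slower trans-fused 5-exo closure, or close through a boat-like arrangement and erode the C1 configuration. The fallback sets out from bromide 8 and returns at 9. Kornblum displacement (NaNO2, phloroglucinol, DMF) gives the nitroalkane F5. Catalytic DBU in MeCN brings about a reversible intramolecular nitro-Michael addition, so the ring closes under thermodynamic control to the trans-hydrindane nitro ester F6, with CH2CO2Me anti to the C7 branch. Radical denitration (Bu3SnH, AIBN, toluene, 110 °C) then gives 9.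

Step 16. During the second, slower enolisation the base may deprotonate the acetate methyl; that enolate can add to the enone intramolecularly or transfer the acyl group. The fallback sets out from 25 and returns at 27. Methanolysis of the acetate (K2CO3, MeOH, 0 °C) gives the hydroxy enone F7. Double methylation through the alkoxide enolate dianion (LiN(i-Pr)2, 2.2 equiv, MeI, twice) gives the gem-dimethyl hydroxy enone F8. Acetylation of the tertiary alcohol (Ac2O, DMAP, Et3N, 40 °C) gives 27.

**Further compounds**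

F1 | step 15 | 8-{[(1S,3aS,4S,7R,7aS)-4-bromo-3a,7-dimethyl-7-(trimethylsilyloxy)octahydro-1H-inden-1-yl]methyl}-1,4-dioxaspiro[4.5]decan-8-ol | OC1(C[C@@H]2CC[C@]3(C)[C@@H](Br)CC[C@@](C)(O[Si](C)(C)C)[C@@H]23)CCC4(CC1)OCCO4
F2 | step 15 | 8-{[(1S,3aS,4S,7R,7aS)-4-bromo-3a,7-dimethyl-7-(trimethylsilyloxy)octahydro-1H-inden-1-yl]methyl}-1,4-dioxaspiro[4.5]decan-8-yl acetate | CC(=O)OC1(C[C@@H]2CC[C@]3(C)[C@@H](Br)CC[C@@](C)(O[Si](C)(C)C)[C@@H]23)CCC4(CC1)OCCO4
F3 | step 15 | 1-{[(1S,3aS,4S,7R,7aS)-4-bromo-3a,7-dimethyl-7-(trimethylsilyloxy)octahydro-1H-inden-1-yl]methyl}-4-oxocyclohexyl acetate | CC(=O)OC1(C[C@@H]2CC[C@]3(C)[C@@H](Br)CC[C@@](C)(O[Si](C)(C)C)[C@@H]23)CCC(=O)CC1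
F4 | step 15 | 1-{[(1S,3aS,4S,7R,7aS)-4-bromo-3a,7-dimethyl-7-(trimethylsilyloxy)octahydro-1H-inden-1-yl]methyl}-4-(trimethylsilyloxy)cyclohex-3-en-1-yl acetate (C1 as in 25) | CC(=O)O[C@]1(C[C@@H]2CC[C@]3(C)[C@@H](Br)CC[C@@](C)(O[Si](C)(C)C)[C@@H]23)CC=C(O[Si](C)(C)C)CC1
F5 | step 5 | methyl (E)-3-[(1S,2S)-6,6-dimethoxy-2-methyl-2-(2-nitroethyl)-3-oxocyclohex-4-en-1-yl]acrylate | COC1(OC)C=CC(=O)[C@@](C)(CC[N+](=O)[O-])[C@@H]1/C=C/C(=O)OC
F6 | step 5 | methyl 2-[7,7-dimethoxy-3a-methyl-2-nitro-4-oxo-2,3,3a,4,7,7a-hexahydro-1H-inden-1-yl]acetate (C1, C3a, C7a as in 9; both C2 epimers) | COC(=O)C[C@@H]2C([N+](=O)[O-])C[C@]3(C)C(=O)C=CC(OC)(OC)[C@@H]23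
F7 | step 16 | (R)-4-{[(1S,3aS,4S,7R,7aS)-4-bromo-3a,7-dimethyl-7-(trimethylsilyloxy)octahydro-1H-inden-1-yl]methyl}-4-hydroxycyclohex-2-en-1-one | O[C@]1(C[C@@H]2CC[C@]3(C)[C@@H](Br)CC[C@@](C)(O[Si](C)(C)C)[C@@H]23)C=CC(=O)CC1
F8 | step 16 | 4-{[(1S,3aS,4S,7R,7aS)-4-bromo-3a,7-dimethyl-7-(trimethylsilyloxy)octahydro-1H-inden-1-yl]methyl}-4-hydroxy-6,6-dimethylcyclohex-2-en-1-one (C4 as in F7) | O[C@]1(C[C@@H]2CC[C@]3(C)[C@@H](Br)CC[C@@](C)(O[Si](C)(C)C)[C@@H]23)C=CC(=O)C(C)(C)C1
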